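| setting | winter | dawn | flask |
|---|---|---|---|
| left-handed substrate | 0.034 M | 0.075 M | 0.050 M |
| right-handed substrate | 0.034 M | 0.075 M | 0.050 M |
| partner | 0.075 M (fed, over 15 h) | 0.075 M (fed, over 15 h) | 0.0750 M (fed, over 15 h) |
| remark | run made earlier; the fed solution adds 0.50 times the starting volume | run made earlier; the fed solution adds 0.50 times the starting volume | the fed solution adds 0.50 times the starting volume |
| time |  |  | 15 d |

| run | time / d | left-handed substrate / % | left-handed product / % |
|---|---|---|---|
| winter | 3.00 | 15.4 | 21.3 |
| winter | 6.00 | 14.3 | 19.4 |
| winter | 10.0 | 13.7 | 19.5 |
| winter | 12.0 | 13.4 | 18.8 |
| winter | 15.0 | 14.0 | 18.9 |
| dawn | 1.25 | 24.8 | 20.4 |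
| dawn | 4.00 | 22.4 | 15.7 |
| dawn | 8.00 | 22.1 | 14.5 |
| dawn | 10.0 | 21.8 | 14.5 |
| dawn | 15.0 | 21.4 | 14.5 |

(standard deviation of a reading: 0.3 percentage points)

- partner is single-handed; left-handed substrate and right-handed substrate are mirror images of each other, charged as a racemate, each of them at the stated concentration
- charges are per starting volume, the dose included; the dosed solution carries all of it
- the reaction counts as stopped when no species that holds the left-handed substrate and right-handed substrate together changes by six tenths of a point or more over the second half of the time
- the handed part of partner does not stay in what it makes, so the products of the two hands are mirror images too

* at 15 d, what has stopped the reaction, if anything has (forward and back rates have come level / the partner has run out first / all of the left-handed substrate has reacted / it is still moving)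
* part of the left-handed substrate and right-handed substrate together gone at 15 d
* the left-handed product standing at 15 d, as a percentage of the left-handed substrate and right-handed substrate together charged
* amount of left-handed product if the flask were left three thousand times as long, in percent of the left-handed substrate and right-handed substrate together charged

0.572 was the number I started from: in the dawn run, by 15.0 d, that much left-handed substrate had been lost per partner charged, mole for mole. So I counted turnovers. My first estimate was the flask's ceiling, since its partner charge allows 75.0% of the substrates charged, but the dawn count stands below one, so I could not expect that. Carrying the dawn count over gave 42.9% lost, but the winter run, with less substrate, counted 0.326, so the count was no constant.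

Both runs and the flask share the partner charge and dosing time, so I interpolated in the logarithm of the substrate concentration. My turnover count T, left-handed substrate lost per partner charged, came to 0.446 for the flask. A straight line in concentration gave 0.422, a doubt worth 1.8 percentage points. I committed to a loss of left-handed substrate in the flask of 33.5% of both substrates charged. In the dawn run, left-handed product stood at half of the left-handed substrate lost, so I took 16.8% for the flask. Dawn product read 14.5% at 8.00 d and 14.5% at 15.0 d, so I kept my flask figure of 16.8% for the long wait. But the readings hold no partner, so they did not tell me why the runs levelled off.

The forecast said forward and back rates have come level, in its words “the fast hand is reversibly balanced”, with 33.5% gone, 16.8% of left-handed product, and 20.3% after the long wait, where it parts from my figure.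

The answer for the flask at 15 d was this: the partner has run out first, with 33.8% gone and 16.9% of left-handed product standing; partner, the limiting reagent, stood at 0% of its charge at 15.0 d, less than the 35% of left-handed substrate left.

partner + left-handed substrate → left-handed product (k = 2.30 M⁻¹ h⁻¹); partner + right-handed substrate → right-handed product (k = 0.0510 M⁻¹ h⁻¹); 2 partner → homo dimer (k = 2.90 M⁻¹ h⁻¹); left-handed product ⇌ right-handed product (k = 0.0150 h⁻¹) The flask's T was 0.435, against my 0.446. A neighbouring flask with 0.019 M of partner counted 0.746, higher than the flask. The flask had come to rest: ten times the time left its conversion unchanged, and after the far longer wait left-handed product stood at 16.9%, 0.0012 points below its value at 15 d.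

The data were generated by integration for substances that don't exist; noise was put on by code.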